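A small charge of 0.10 M electrophile meets 0.200 M nucleophile, twice as much, so the electrophile is the limiting reagent. The south-west run has the same charges as the asked flask, so its readings are that flask's own early hours, and they must be carried on from 3.00 h to 8.0 h.

- south-west: electrophile 0.10 M; nucleophile 0.20 M; buffer base 0.20 M; buffer acid 0.10 M; the very flask that is asked about, followed so far
- flask: electrophile 0.10 M; nucleophile 0.200 M; buffer base 0.200 M; buffer acid 0.100 M; time 8.0 h

- south-west (time / h: electrophile / %, target / %): 0.250: 84.8, 9.0; 0.833: 63.1, 25.6; 1.33: 50.2, 37.3; 2.50: 32.1, 53.2; 3.00: 30.9, 59.6

(scatter of a reading: 1 percentage point)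

- a reading or a percentage of target counts all its forms, free or not
- what has gone from electrophile into another species counts as reacted, even if it can come back
- the earlier runs do not show the pH; that part of a forecast is a guess
- a reading of electrophile is of its free form alone

* part of the electrophile that has reacted at 8.0 h
* pH of the solution at 8.0 h

My own reckoning replaces the curve of c(nucleophile) by its mean over a span, which treats the electrophile as pseudo-first-order. Each target takes one nucleophile, so between 1.33 h and 3.00 h the readings give a mean c(nucleophile) of 0.152 M. The free electrophile of the south-west run falls from 50.2% to 30.9% over that span, which gives a reading of 1.92 L mol⁻¹ h⁻¹ for the mean-nucleophile rate constant, the fall of ln c(electrophile) per hour divided by mean c(nucleophile). This reckoning sets the end of the remaining span at c(nucleophile) = 0.100 M, the charge less one nucleophile per electrophile charged, so the mean for that span is taken as 0.120 M. That leaves 9.76% free, hence 90.2% reacted. To check the error of the mean, holding c(nucleophile) at either end of the span instead leaves 8.04% or 11.8%.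

The forecast is lower than this reckoning, at 85% reacted within 74% to 94%, and it puts the pH at 6.5 within 4.5 to 8.5, adding “The pH is a pure guess”.

The flask gives 89.3% reacted, and its pH of 8.73 stands above the forecast's range for the pH.

    buffer acid ⇌ buffer base + acid, settled at all times (K = 1.30 × 10⁻⁹ M)
    electrophile + nucleophile → acid + target + leaving group (k = 2.18 L mol⁻¹ h⁻¹)
    protonated nucleophile ⇌ nucleophile + acid, settled at all times (K = 4.00 × 10⁻⁸ M)
    electrophile + target ⇌ idle adduct, settled at all times (K = 7.99 L mol⁻¹)

The neighbour charged with 0.050 M of nucleophile, 0.500 equiv against the electrophile, takes the same reckoning from its charge to 8.0 h. Its free nucleophile ends at 30% of its own charge, so the mean of its two ends is 0.0324 M, and with this as mean c(nucleophile) the carried constant reckons 60.8% of the electrophile free. The neighbour ends with 54.6% of its electrophile free and 45.4% reacted.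

The readings are calculated from invented constants; scatter was added.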